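**Strategy.** Everything rests on removing C2 of pyranone ring C. In the target this carbon is at the carboxylic-acid oxidation level (not the carbonic level) and carries only C3, O1 and the furan oxygen. Taking it out leaves a deoxybenzoin whose benzylic carbon (C3) and ring A phenol (C8a–OH) become its bonding partners. Carbon disulfide, a carbonic-level one-carbon unit, puts it back in one operation: C2–C3 and C2–O1 form, ring C closes, and S-methylation leaves a thioether at C2 that the C2' oxygen later displaces to close the furan. The precursor is a 2-hydroxydeoxybenzoin with the prenylated chroman ring A and chroman ring D complete and the C7, C2' and C5' oxygens as methoxymethyl ethers.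

Key step: step 12

Remark: the target has no stereocentre; isoflavone numbering (O1, C2–C8a, primed ring D) is used for the late compounds and chroman numbering for the fragments.
Remark: Lewis-acid acylation of a prenylated, acetal-protected ring A would cyclise the prenyl group and strip the acetals, so the deoxybenzoin is made by ketone α-arylation and the prenyl group is installed last by Claisen rearrangement.

**Route**

Step 1
Reactants: 1 2,5-dihydroxybenzaldehyde
Product: 2 2,5-bis(methoxymethoxy)benzaldehyde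
Conditions: MOMCl (3 equiv), i-Pr2NEt, CH2Cl2, 0 °C to rt
Reagents that add atoms: chloromethyl methyl ether (MOMCl), COCCl
Why: Williamson-type O-alkylation with the reactive α-chloro ether protects both phenols, including the one hydrogen-bonded to the aldehyde, as base-stable acetals.

Step 2
Reactants: 2 2,5-bis(methoxymethoxy)benzaldehyde
Product: 4 2,5-bis(methoxymethoxy)phenol, via aryl formate 3 (not isolated)
Conditions: mCPBA, CH2Cl2, 0 °C to rt; aqueous NaHCO3 wash; crude formate, K2CO3 (cat.), MeOH, rt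
Reagents that add atoms: 3-chloroperoxybenzoic acid (mCPBA), O=C(OO)c1cccc(Cl)c1
Why: Baeyer–Villiger (Dakin-type) oxidation, in which the electron-rich aryl group migrates to give the aryl formate, followed by mild methanolysis, turns the formyl carbon into the phenol oxygen that will become the ring D pyran oxygen.

Step 3
Reactants: 4 2,5-bis(methoxymethoxy)phenol
Product: 5 4-bromo-2,5-bis(methoxymethoxy)phenol
Conditions: NBS (1.0 equiv), MeCN, −20 to 0 °C
Reagents that add atoms: N-bromosuccinimide (NBS), O=C1CCC(=O)N1Br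
Why: Electrophilic aromatic bromination goes para to the free hydroxyl, the strongest activator, which marks the future C1' before the chromene alkene exists.

Step 4
Reactants: 5 4-bromo-2,5-bis(methoxymethoxy)phenol, 6 3-chloro-3-methylbut-1-yne
Product: 8 6-bromo-5,8-bis(methoxymethoxy)-2,2-dimethyl-2H-chromene, via aryl propargyl ether 7 (not isolated)
Conditions: 6, DBU, CuCl2·2H2O (cat.), MeCN, 0 °C; crude ether, o-xylene, 140 °C
Reagents that add atoms: none
Why: Copper-catalysed propargylic O-alkylation, then aryl propargyl ether Claisen rearrangement, 1,5-hydrogen shift and oxa-6π electrocyclisation build the 2,2-dimethylchromene, and the single free ortho carbon fixes the regiochemistry.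

Step 5
Reactants: 9 1-(2,4,6-trihydroxyphenyl)ethanone
Product: 10 1-[2,4-bis(benzyloxy)-6-hydroxyphenyl]ethanone
Conditions: BnBr (2.05 equiv), K2CO3, acetone, reflux
Reagents that add atoms: benzyl bromide, BrCc1ccccc1
Why: Williamson benzylation takes the two more acidic hydroxyls and leaves the one hydrogen-bonded to the acetyl group free.

Step 6
Reactants: 10 1-[2,4-bis(benzyloxy)-6-hydroxyphenyl]ethanone, 6 3-chloro-3-methylbut-1-yne
Product: 12 1-[5,7-bis(benzyloxy)-2,2-dimethyl-2H-chromen-8-yl]ethanone, via aryl propargyl ether 11 (not isolated)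
Conditions: 6, DBU, CuCl2·2H2O (cat.), MeCN, 0 °C to rt; crude ether, PhNEt2, 190 °C
Reagents that add atoms: none
Why: The same propargylation/Claisen/electrocyclisation sequence on the remaining phenol can only use the one free ortho carbon (the other bears the acetyl group), so the pyran oxygen ends up ortho to the acyl group as the future C5–O/C6 ring requires.

Step 7
Reactants: 12 1-[5,7-bis(benzyloxy)-2,2-dimethyl-2H-chromen-8-yl]ethanone, 8 6-bromo-5,8-bis(methoxymethoxy)-2,2-dimethyl-2H-chromene
Product: 13 1-[5,7-bis(benzyloxy)-2,2-dimethyl-2H-chromen-8-yl]-2-[5,8-bis(methoxymethoxy)-2,2-dimethyl-2H-chromen-6-yl]ethanone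
Conditions: Pd2(dba)3 (cat.), XPhos, NaOtBu, toluene, 80 °C
Reagents that add atoms: none
Why: Palladium-catalysed ketone α-arylation (Buchwald–Hartwig type: oxidative addition of the aryl bromide to zerovalent palladium, enolate transmetalation, reductive elimination) joins two fully protected partners, and the bulky biaryl phosphine favours monoarylation of the methyl ketone.

Step 8
Reactants: 13 1-[5,7-bis(benzyloxy)-2,2-dimethyl-2H-chromen-8-yl]-2-[5,8-bis(methoxymethoxy)-2,2-dimethyl-2H-chromen-6-yl]ethanone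
Product: 14 2-[5,8-bis(methoxymethoxy)-2,2-dimethylchroman-6-yl]-1-(5,7-dihydroxy-2,2-dimethylchroman-8-yl)ethanone
Conditions: H2 (1 atm), 10% Pd/C, EtOAc–EtOH, rt
Reagents that add atoms: none
Why: One catalytic hydrogenation saturates both chromene double bonds and hydrogenolyses both benzyl ethers, while the acetals and the hindered aryl ketone are inert under neutral conditions.

Step 9
Reactants: 14 2-[5,8-bis(methoxymethoxy)-2,2-dimethylchroman-6-yl]-1-(5,7-dihydroxy-2,2-dimethylchroman-8-yl)ethanone, 6 3-chloro-3-methylbut-1-yne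
Product: 15 2-[5,8-bis(methoxymethoxy)-2,2-dimethylchroman-6-yl]-1-{7-hydroxy-2,2-dimethyl-5-[(2-methylbut-3-yn-2-yl)oxy]chroman-8-yl}ethanone
Conditions: 6 (1.5 equiv), DBU, CuCl2·2H2O (cat.), MeCN, 0 °C
Reagents that add atoms: none
Why: Copper-catalysed propargylic O-alkylation selects the more acidic hydroxyl para to the ketone, because the ortho hydroxyl is held in a hydrogen bond to the carbonyl.

Step 10
Reactants: 15 2-[5,8-bis(methoxymethoxy)-2,2-dimethylchroman-6-yl]-1-{7-hydroxy-2,2-dimethyl-5-[(2-methylbut-3-yn-2-yl)oxy]chroman-8-yl}ethanone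
Product: 17 2-[5,8-bis(methoxymethoxy)-2,2-dimethylchroman-6-yl]-1-[5,7-dihydroxy-2,2-dimethyl-6-(3-methylbut-2-en-1-yl)chroman-8-yl]ethanone, via 1,1-dimethylallyl ether 16 (not isolated)
Conditions: H2 (1 atm), Pd/CaCO3–Pb(OAc)2, quinoline, EtOAc, rt; filter; then o-xylene, 130 °C
Reagents that add atoms: none
Why: Lindlar semihydrogenation gives the aryl 1,1-dimethylallyl ether, whose aromatic Claisen rearrangement delivers a normal prenyl group to the only free ortho carbon and regenerates the phenol.

Step 11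
Reactants: 17 2-[5,8-bis(methoxymethoxy)-2,2-dimethylchroman-6-yl]-1-[5,7-dihydroxy-2,2-dimethyl-6-(3-methylbut-2-en-1-yl)chroman-8-yl]ethanone
Product: 18 2-[5,8-bis(methoxymethoxy)-2,2-dimethylchroman-6-yl]-1-[7-hydroxy-5-(methoxymethoxy)-2,2-dimethyl-6-(3-methylbut-2-en-1-yl)chroman-8-yl]ethanone
Conditions: MOMCl (1.3 equiv), i-Pr2NEt, CH2Cl2, 0 °C to rt
Reagents that add atoms: chloromethyl methyl ether (MOMCl), COCCl
Why: Acetal-forming O-alkylation under amine base protects only the hydroxyl para to the ketone, since the ortho hydroxyl is hydrogen-bonded and flanked by the prenyl and acyl groups.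

Step 12
Reactants: 18 2-[5,8-bis(methoxymethoxy)-2,2-dimethylchroman-6-yl]-1-[7-hydroxy-5-(methoxymethoxy)-2,2-dimethyl-6-(3-methylbut-2-en-1-yl)chroman-8-yl]ethanone, 19 carbon disulfide
Product: 21 9-[5,8-bis(methoxymethoxy)-2,2-dimethylchroman-6-yl]-5-(methoxymethoxy)-2,2-dimethyl-6-(3-methylbut-2-en-1-yl)-8-(methylsulfanyl)-3,4-dihydro-2H,10H-pyrano[2,3-f]chromen-10-one, via chromene-2-thione potassium salt 20 (not isolated)
Conditions: KOtBu (2.5 equiv), 19 (3 equiv), THF, 0 °C to rt; then MeI (3 equiv), 0 °C to rt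
Reagents that add atoms: iodomethane, CI
Why: KOtBu forms the phenoxide/enolate dianion of 18, whose benzylic carbon (C3, the only enolisable position) adds to CS2 to give a β-keto dithiocarboxylate; the C8a phenoxide then attacks the thiocarbonyl carbon and hydrosulfide is lost, so C2–C3 and C2–O1 form and ring C closes as the 4-hydroxychromene-2-thione anion 20, which MeI methylates on sulfur. This is the established conversion of 2-hydroxyaryl ketones with CS2 and base into 4-hydroxy-2H-chromene-2-thiones, followed by S-alkylation to 2-(alkylthio)chromones. Ring C closes by a 6-exo-trig addition–elimination at the dithiocarboxylate carbon, and no stereocentre is created. The step needs closure through the C8a oxygen only and alkylation on sulfur only: the C5 oxygen is locked in the chroman ring, the C7, C2' and C5' oxygens are acetals, and the soft sulfur of the ambident anion is the most nucleophilic site toward MeI. If MeI intercepts the open dithiocarboxylate first, the resulting ketene dithioacetal closes by phenoxide addition–elimination to the same product 21.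

Step 13
Reactants: 21 9-[5,8-bis(methoxymethoxy)-2,2-dimethylchroman-6-yl]-5-(methoxymethoxy)-2,2-dimethyl-6-(3-methylbut-2-en-1-yl)-8-(methylsulfanyl)-3,4-dihydro-2H,10H-pyrano[2,3-f]chromen-10-one
Product: 22 9-(5,8-dihydroxy-2,2-dimethylchroman-6-yl)-5-hydroxy-2,2-dimethyl-6-(3-methylbut-2-en-1-yl)-8-(methylsulfanyl)-3,4-dihydro-2H,10H-pyrano[2,3-f]chromen-10-one
Conditions: 3 M aq. HCl, MeOH–THF, 45 °C, Ar
Reagents that add atoms: none
Why: Acid-catalysed acetal exchange with methanol removes the three methoxymethyl groups under conditions mild enough to spare the prenyl alkene and the tertiary chroman ethers; any closure to 23 that already occurs here is harmless.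

Step 14
Reactants: 22 9-(5,8-dihydroxy-2,2-dimethylchroman-6-yl)-5-hydroxy-2,2-dimethyl-6-(3-methylbut-2-en-1-yl)-8-(methylsulfanyl)-3,4-dihydro-2H,10H-pyrano[2,3-f]chromen-10-one
Product: 23 target coumaronochromone CNP0081329.0
Conditions: K2CO3, DMF, 80 °C, Ar
Reagents that add atoms: none
Why: Intramolecular nucleophilic vinylic substitution (5-endo-trig addition–elimination) closes the furan ring: the C2' phenoxide adds to C2 of the vinylogous thioester and methanethiolate leaves.

**Compound list**

1 | 2,5-dihydroxybenzaldehyde | O=Cc1cc(O)ccc1O | starting material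
2 | 2,5-bis(methoxymethoxy)benzaldehyde | COCOc1ccc(OCOC)c(C=O)c1 | intermediate
3 | 2,5-bis(methoxymethoxy)phenyl formate (formed in situ) | O=COc1cc(OCOC)ccc1OCOC | intermediate
4 | 2,5-bis(methoxymethoxy)phenol | Oc1cc(OCOC)ccc1OCOC | intermediate
5 | 4-bromo-2,5-bis(methoxymethoxy)phenol | Oc1cc(OCOC)c(Br)cc1OCOC | intermediate
6 | 3-chloro-3-methylbut-1-yne | CC(C)(Cl)C#C | starting material
7 | 1-bromo-2,5-bis(methoxymethoxy)-4-[(2-methylbut-3-yn-2-yl)oxy]benzene (formed in situ) | C#CC(C)(C)Oc1cc(OCOC)c(Br)cc1OCOC | intermediate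
8 | 6-bromo-5,8-bis(methoxymethoxy)-2,2-dimethyl-2H-chromene | CC1(C)C=Cc2c(OCOC)c(Br)cc(OCOC)c2O1 | intermediate
9 | 1-(2,4,6-trihydroxyphenyl)ethanone (2',4',6'-trihydroxyacetophenone) | CC(=O)c1c(O)cc(O)cc1O | starting material
10 | 1-[2,4-bis(benzyloxy)-6-hydroxyphenyl]ethanone | CC(=O)c1c(O)cc(OCc2ccccc2)cc1OCc1ccccc1 | intermediate
11 | 1-{2,4-bis(benzyloxy)-6-[(2-methylbut-3-yn-2-yl)oxy]phenyl}ethanone (formed in situ) | CC(=O)c1c(OC(C)(C)C#C)cc(OCc2ccccc2)cc1OCc1ccccc1 | intermediate
12 | 1-[5,7-bis(benzyloxy)-2,2-dimethyl-2H-chromen-8-yl]ethanone | CC(=O)c1c(OCc2ccccc2)cc(OCc2ccccc2)c2C=CC(C)(C)Oc12 | intermediate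
13 | 1-[5,7-bis(benzyloxy)-2,2-dimethyl-2H-chromen-8-yl]-2-[5,8-bis(methoxymethoxy)-2,2-dimethyl-2H-chromen-6-yl]ethanone | O=C(Cc1cc(OCOC)c2OC(C)(C)C=Cc2c1OCOC)c1c(OCc2ccccc2)cc(OCc2ccccc2)c2C=CC(C)(C)Oc12 | intermediate
14 | 2-[5,8-bis(methoxymethoxy)-2,2-dimethylchroman-6-yl]-1-(5,7-dihydroxy-2,2-dimethylchroman-8-yl)ethanone | O=C(Cc1cc(OCOC)c2OC(C)(C)CCc2c1OCOC)c1c(O)cc(O)c2CCC(C)(C)Oc12 | intermediate
15 | 2-[5,8-bis(methoxymethoxy)-2,2-dimethylchroman-6-yl]-1-{7-hydroxy-2,2-dimethyl-5-[(2-methylbut-3-yn-2-yl)oxy]chroman-8-yl}ethanone | O=C(Cc1cc(OCOC)c2OC(C)(C)CCc2c1OCOC)c1c(O)cc(OC(C)(C)C#C)c2CCC(C)(C)Oc12 | intermediate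
16 | 2-[5,8-bis(methoxymethoxy)-2,2-dimethylchroman-6-yl]-1-{7-hydroxy-2,2-dimethyl-5-[(2-methylbut-3-en-2-yl)oxy]chroman-8-yl}ethanone (formed in situ) | O=C(Cc1cc(OCOC)c2OC(C)(C)CCc2c1OCOC)c1c(O)cc(OC(C)(C)C=C)c2CCC(C)(C)Oc12 | intermediate
17 | 2-[5,8-bis(methoxymethoxy)-2,2-dimethylchroman-6-yl]-1-[5,7-dihydroxy-2,2-dimethyl-6-(3-methylbut-2-en-1-yl)chroman-8-yl]ethanone | O=C(Cc1cc(OCOC)c2OC(C)(C)CCc2c1OCOC)c1c(O)c(CC=C(C)C)c(O)c2CCC(C)(C)Oc12 | intermediate
18 | 2-[5,8-bis(methoxymethoxy)-2,2-dimethylchroman-6-yl]-1-[7-hydroxy-5-(methoxymethoxy)-2,2-dimethyl-6-(3-methylbut-2-en-1-yl)chroman-8-yl]ethanone (the 2-hydroxydeoxybenzoin) | CC(C)=CCc1c(OCOC)c2CCC(C)(C)Oc2c(C(=O)Cc2cc(OCOC)c3OC(C)(C)CCc3c2OCOC)c1O | intermediate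
19 | carbon disulfide | S=C=S | starting material
20 | 9-[5,8-bis(methoxymethoxy)-2,2-dimethylchroman-6-yl]-10-hydroxy-5-(methoxymethoxy)-2,2-dimethyl-6-(3-methylbut-2-en-1-yl)-3,4-dihydro-2H,8H-pyrano[2,3-f]chromene-8-thione (potassium salt in the flask) | S=c1oc2c(CC=C(C)C)c(OCOC)c3CCC(C)(C)Oc3c2c(O)c1-c1cc(OCOC)c2OC(C)(C)CCc2c1OCOC | intermediate
21 | 9-[5,8-bis(methoxymethoxy)-2,2-dimethylchroman-6-yl]-5-(methoxymethoxy)-2,2-dimethyl-6-(3-methylbut-2-en-1-yl)-8-(methylsulfanyl)-3,4-dihydro-2H,10H-pyrano[2,3-f]chromen-10-one (the 2-(methylthio)isoflavone) | CSc1oc2c(CC=C(C)C)c(OCOC)c3CCC(C)(C)Oc3c2c(=O)c1-c1cc(OCOC)c2OC(C)(C)CCc2c1OCOC | intermediate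
22 | 9-(5,8-dihydroxy-2,2-dimethylchroman-6-yl)-5-hydroxy-2,2-dimethyl-6-(3-methylbut-2-en-1-yl)-8-(methylsulfanyl)-3,4-dihydro-2H,10H-pyrano[2,3-f]chromen-10-one | CSc1oc2c(CC=C(C)C)c(O)c3CCC(C)(C)Oc3c2c(=O)c1-c1cc(O)c2OC(C)(C)CCc2c1O | intermediate
23 | CNP0081329.0: coumaronochromone with 7-OH, 8-prenyl, a 2,2-dimethyldihydropyran fused through O–C5 and C6, 5'-OH, a 2,2-dimethyldihydropyran fused through O–C4' and C3', and the furan oxygen bridging C2 and C2' (achiral) | CC(C)=CCc1c(O)c2c(c3c(=O)c4c(oc13)oc1c3c(c(O)cc14)OC(C)(C)CC3)OC(C)(C)CC2 | target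

**Totals**

Total step count: 14. Longest linear sequence: 12 steps (steps 1–4, then 7–14, from compound 1).

**Steps most likely to fail**

Step 12 (key step). Ring closure of the hindered C8a phenoxide onto the dithiocarboxylate may be incomplete. Double S-methylation of the open-chain adduct may then stall, leaving acyclic sulfur compounds instead of ring C. The fallback sets out from 18 and returns at 21. Condensation of 18 with N,N-dimethylformamide dimethyl acetal (toluene, 100 °C) is the standard formic-level isoflavone closure and gives the 2-unsubstituted isoflavone F1. C2–H, the most acidic ring position, is then metalated with TMPMgCl·LiCl (THF, −40 °C) and quenched with S-methyl methanethiosulfonate, which installs the methylthio group and gives 21.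

Step 7. Transmetalation and reductive elimination between a doubly ortho-substituted aryl ketone enolate and an ortho-alkoxy aryl bromide may be slow. Protodebromination of the bromide or aldol self-condensation of the ketone could then take over. The fallback reverses the polarity of the same bond; it sets out from 12 and 8 and returns at 13. The lithium enolate of 12 (LiHMDS, THF, −78 °C) is brominated with NBS to the α-bromo ketone F2. Separately, 8 is converted by Miyaura borylation (B2pin2, Pd(dppf)Cl2, KOAc, dioxane, 80 °C) into the aryl pinacol boronate F3. Suzuki–Miyaura coupling of F2 with F3 (Pd(OAc)2, P(o-tolyl)3, K3PO4, THF–water, 60 °C) then gives 13.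

Step 14. Ionisation of the C7 hydroxyl lowers the electrophilicity of C2, so the addition–elimination may stall, and prolonged heating in base may air-oxidise the electron-rich hydroquinone-type ring D. The fallback raises the leaving-group ability at C2 before the phenols are freed; it sets out from 21 and returns at 23. One equivalent of mCPBA (CH2Cl2, −78 °C, where sulfur is oxidised faster than the trisubstituted alkene) gives the racemic sulfoxide F4. The acid conditions of step 13 then remove the acetals to give the triol sulfoxide F5, which closes to 23 in the same flask or on brief treatment with K2CO3 at room temperature, with loss of the sulfinyl group.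

**Further compounds**

F1 | step 12 | 9-[5,8-bis(methoxymethoxy)-2,2-dimethylchroman-6-yl]-5-(methoxymethoxy)-2,2-dimethyl-6-(3-methylbut-2-en-1-yl)-3,4-dihydro-2H,10H-pyrano[2,3-f]chromen-10-one (2-unsubstituted isoflavone) | O=c1c(-c2cc(OCOC)c3OC(C)(C)CCc3c2OCOC)coc2c(CC=C(C)C)c(OCOC)c3CCC(C)(C)Oc3c12
F2 | step 7 | 1-[5,7-bis(benzyloxy)-2,2-dimethyl-2H-chromen-8-yl]-2-bromoethanone | O=C(CBr)c1c(OCc2ccccc2)cc(OCc2ccccc2)c2C=CC(C)(C)Oc12
F3 | step 7 | 2-[5,8-bis(methoxymethoxy)-2,2-dimethyl-2H-chromen-6-yl]-4,4,5,5-tetramethyl-1,3,2-dioxaborolane | CC1(C)C=Cc2c(OCOC)c(B3OC(C)(C)C(C)(C)O3)cc(OCOC)c2O1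
F4 | step 14 | 9-[5,8-bis(methoxymethoxy)-2,2-dimethylchroman-6-yl]-5-(methoxymethoxy)-2,2-dimethyl-6-(3-methylbut-2-en-1-yl)-8-(methylsulfinyl)-3,4-dihydro-2H,10H-pyrano[2,3-f]chromen-10-one (racemic at sulfur) | CS(=O)c1oc2c(CC=C(C)C)c(OCOC)c3CCC(C)(C)Oc3c2c(=O)c1-c1cc(OCOC)c2OC(C)(C)CCc2c1OCOC
F5 | step 14 | 9-(5,8-dihydroxy-2,2-dimethylchroman-6-yl)-5-hydroxy-2,2-dimethyl-6-(3-methylbut-2-en-1-yl)-8-(methylsulfinyl)-3,4-dihydro-2H,10H-pyrano[2,3-f]chromen-10-one (racemic at sulfur, formed in situ) | CS(=O)c1oc2c(CC=C(C)C)c(O)c3CCC(C)(C)Oc3c2c(=O)c1-c1cc(O)c2OC(C)(C)CCc2c1O
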